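## The problem

The target 27 is a 3,3'-linked dimer of two 4-aryl-chroman-2-ones. Each lactone is numbered O1, C2, C3, C4, C4a–C8a, unprimed for the 5,7-dihydroxy half (ring A) and primed for the 5,6,7,8-tetrahydroxy half (ring B). The four contiguous stereocentres are 3R,4R,3'S,4'R, so ring A is 3,4-trans and ring B is 3',4'-cis. The trans lactone is the stable arrangement, and C3 follows C4 by equilibration; the cis lactone is not, so C3' and C4' must be set kinetically and must not meet base afterwards, because C3 and C3' are α to aryl ester carbonyls. Induction from C3 to C3' across a freely rotating bond is a weak lever, so C3' needs its own controller. Both lactones are aryl esters that alkoxides and amines open, the free ring B is a 1,2,3,4-tetrahydroxybenzene that oxidizes in air, and eight phenols must be carried masked. The enabling feature is the fragment C4–C3–C3': C4 bears a 4-oxygenated aryl donor, and C3 and C3' each bear a carbonyl carbon (C2 and C2'). The three carbons are therefore a ring-opened 3-arylcyclopropane-1,2-dicarbonyl whose missing bond is C4–C3', and the arene to be attached at C4 is phloroglucinol, whose three ring carbons are equivalent.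

## Retrosynthesis

**27 ⇒ 26 (eight O–CH3 bonds).** All phenols are carried as methyl ethers. They tolerate the Lewis acids and organometallic reagents of the route, they are already present in the purchasable ring B arene, and BBr3 removes them without base. Benzyl ethers would allow a neutral hydrogenolysis but would make the pentaoxygenated ring B far longer to prepare. The forward step must cleave eight ethers without enolizing C3'.

**26 ⇒ 14 + 22 (C3'–C4' and O1'–C2', ring B).** Ring B is cut last so that the kinetically set cis lactone sees only one further step. Both of its stereocentres arise in one C–C bond formation between the enolate 23 of imide 14 and the ortho-quinone methide 24 released from benzhydrol 22; acyl transfer in adduct 25 then closes the lactone. The acyl oxazolidinone this needs is the same group the cyclopropane step needs as chelating acceptor. Imide 14 holds all of ring A; 22 is racemic because its carbinol centre becomes sp2 in 24. The forward reaction must control the enolate face (C3') and the relative topicity (C4').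

**14 ⇒ 13 ⇒ 10 + 11 (C4–C4a and O1–C2; C4–C3' reconnected).** After removing the two methyl ethers (14 ⇒ 13), ring A is cut at the aryl–C4 bond and the lactone C–O bond, and C4 is rejoined to C3' as cyclopropane 10. A second enolate/quinone methide annulation for ring A would be the neighbouring cut, but it would need another stereoselective C–C bond formation. The cyclopropane cut instead makes C4 the result of a stereospecific inversion, takes the trans relation from the ring geometry, and uses phloroglucinol 11 with no regiochemical choice. The forward reaction must break the bond to the imide-bearing carbon and not the one to the ester-bearing carbon, must go with inversion, and must lactonize on the ester.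

**10 ⇒ 7 + 8; 7 ⇒ 6 (acyl–N bond; ester C–O bond).** The imide comes from hemiester 7 and (S)-4-benzyl-oxazolidinone 8, and 7 from meso anhydride 6 by enantiotopic-group-selective methanolysis. All three cyclopropane stereocentres then derive from one desymmetrization, and the two carbonyls of 6 become C2 (ester) and C2' (imide). The oxazolidinone is used as its 4-benzyl derivative so that it later controls C3' and converts any antipodal hemiester into a separable diastereomer.

**6 ⇒ 2 + 3; 2 ⇒ 1 (two cyclopropane bonds).** The anhydride comes from maleic anhydride 3 and the aryldiazomethane 4 made from hydrazone 2 of aldehyde 1, through pyrazoline 5. The five-membered anhydride enforces the cis relation of the acyl groups; the aryl group must end trans to them.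

**22 ⇒ 20 + 21; 20 ⇒ 18; 18 ⇒ 15.** The benzhydrol comes from salicylaldehyde 20 and Grignard reagent 21, the aldehyde from phenol 18 by ortho-formylation at its only free position, and 18 from symmetric arene 15 by lithiation, borylation and oxidation. Each step is regiochemically forced.

## Roads not taken

**Alternative 1:** Ring A is cut at C3–C4 and O1–C2 at the lactol oxidation level. Aldehyde A2, which already carries the finished cis ring B lactone, forms an enamine with a diarylprolinol silyl ether (acetic acid co-catalyst). The enamine adds to the quinone methide from benzhydrol A3, and the phenol closes to lactol A1 as C2 epimers; oxidation to the lactone and demethylation follow.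
- Merits: amine-catalysed α-alkylation of aldehydes by quinone methides is well precedented, usually trans-selective and catalyst-controlled, and the union is convergent. In precedent it is ahead of the cyclopropane opening chosen here.
- Weak points: the cis lactone must be made first, so the hardest stereochemical problem is only moved. That aryl ester, with its epimerizable C3', must then survive a secondary amine/acid medium and a lactol oxidation. The enamine is β-branched by the bulky stereogenic C3', so rate and catalyst/substrate matching are open, and one redox step is added.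
- Comparison: against the better precedent, the chosen plan sets a stereospecific origin of C4, absolute configuration from a meso compound, and a sequence in which the cis lactone is the last ring made.

**Alternative 2:** Only O1'–C8a' is cut. Quinone acid A5 (ring B as a 2,3-dimethoxy-1,4-benzoquinone) is treated with Sc(OTf)3 or CF3CO2H; the carboxyl oxygen adds to quinone carbon C8a' and tautomerization gives hydroquinone lactone A4.
- Merits: acidic, redox-neutral, touches no stereocentre, and frees two ring B phenols, so six instead of eight ethers remain. It is gentler on the cis centre than an enolate step.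
- Weak points: the step makes neither a C–C bond nor a stereocentre, so C3' and C4' must be set in an open chain with no ring to help. A5 requires oxidizing one tetramethoxyarene in the presence of three other electron-rich rings. Carboxylic acids are poor oxygen donors toward quinones, and A4 can be oxidized by unreacted A5.
- Comparison: the chosen plan also closes ring B under acid (25 → 26) but forms C3'–C4' in the same operation under auxiliary control. It does carry two more methyl ethers into the last step.

**Alternative 3:** Ring B is cut at O1'–C8a' and C4'–C4a'. CsF releases 3,4,5,6-tetramethoxybenzyne from silyl triflate A8; the cesium carboxylate of cinnamic acid A7 adds to the aryne, the aryl anion adds to C4', and protonation at C3' gives A6, which is identical with 26.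
- Merits: a symmetrical aryne has no regiochemistry, and the whole pentaoxygenated ring arrives in one step without benzhydrol 22. If it worked as drawn it would be shorter than the chosen route.
- Weak points: the usual fate of the aryl anion from an aryne and a carboxylate is attack on the nearby acyl carbon (giving ortho-hydroxyaryl ketones and, from acrylic acids, chroman-4-ones), not six-ring conjugate addition. C4' and C3' would both be set with only the remote ring A as control, in a basic fluoride medium, and the cis isomer is the less stable one. A8 itself needs several steps.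
- Comparison: against its brevity the chosen plan sets a named control element for each of the four stereocentres.

Key step: step 5

Assumption: 1,2,3,4-tetramethoxybenzene (15) is taken as purchasable, and the sense of the quinine-mediated methanolysis in step 3 is assigned by analogy with bicyclic succinic anhydrides (quinidine gives the antipode).

## Steps

Step 1
Reactants: 1 4-methoxybenzaldehyde
Product: 2 (E)-(4-methoxybenzylidene)hydrazine
Conditions: N2H4·H2O (5 equiv), EtOH, 0 → 23 °C
Reagents that add atoms: hydrazine monohydrate, NN.O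
Why: Hydrazone formation; adding the aldehyde to excess hydrazine suppresses the azine.

Step 2
Reactants: 2 (E)-(4-methoxybenzylidene)hydrazine, 3 maleic anhydride
Product: 6 meso-6-exo-(4-methoxyphenyl)-3-oxabicyclo[3.1.0]hexane-2,4-dione, via 1-(diazomethyl)-4-methoxybenzene 4 (not isolated), via cis-fused 1-pyrazoline adduct 5 (not isolated)
Conditions: MnO2, CH2Cl2, 0 °C, filter; then 3, CH2Cl2, −20 → 23 °C; then toluene, 60 °C
Reagents that add atoms: none
Why: MnO2 dehydrogenates the hydrazone to aryldiazomethane 4, which adds to the electron-poor alkene (1,3-dipolar cycloaddition); pyrazoline 5 loses N2 on warming (ring contraction) to the cyclopropane. The five-membered anhydride enforces the cis fusion, and the aryl group should end exo (trans to both carbonyls), the less hindered cycloaddition mode and the more stable closure; 6 is meso, so no absolute configuration is at stake.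

Step 3
Reactants: 6 meso-6-exo-(4-methoxyphenyl)-3-oxabicyclo[3.1.0]hexane-2,4-dione
Product: 7 (1S,2R,3S)-2-(methoxycarbonyl)-3-(4-methoxyphenyl)cyclopropane-1-carboxylic acid
Conditions: quinine (1.1 equiv), MeOH (3 equiv), toluene, −55 °C
Reagents that add atoms: methanol, CO
Why: Cinchona-alkaloid-mediated methanolysis of a meso cyclic anhydride (desymmetrization): the quinuclidine nitrogen delivers methanol to one of the two enantiotopic carbonyls. This decides which ring carbon becomes C3 (ester) and which C3' (acid, later imide), and so fixes the absolute configuration of all three cyclopropane carbons.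

Step 4
Reactants: 7 (1S,2R,3S)-2-(methoxycarbonyl)-3-(4-methoxyphenyl)cyclopropane-1-carboxylic acid, 8 (S)-4-benzyl-1,3-oxazolidin-2-one
Product: 10 methyl (1R,2S,3S)-2-{[(4S)-4-benzyl-2-oxo-1,3-oxazolidin-3-yl]carbonyl}-3-(4-methoxyphenyl)cyclopropane-1-carboxylate, via mixed pivalic anhydride 9 (not isolated)
Conditions: PivCl, Et3N, THF, −20 °C; then 8, LiCl, 23 °C
Reagents that add atoms: none
Why: N-acylation of the oxazolidinone through the mixed pivalic anhydride under LiCl/Et3N; the cyclopropane α-carbons do not enolize here. Any antipodal hemiester becomes a diastereomer of 10 and is removed by crystallization or chromatography.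

Step 5
Reactants: 10 methyl (1R,2S,3S)-2-{[(4S)-4-benzyl-2-oxo-1,3-oxazolidin-3-yl]carbonyl}-3-(4-methoxyphenyl)cyclopropane-1-carboxylate, 11 phloroglucinol
Product: 13 (3S,4R)-3-{2-[(4S)-4-benzyl-2-oxo-1,3-oxazolidin-3-yl]-2-oxoethyl}-5,7-dihydroxy-4-(4-methoxyphenyl)chroman-2-one, via ring-opened trihydroxyphenyl methyl ester 12 (not isolated)
Conditions: Sc(OTf)3 (20 mol %), 11 (3 equiv), MeNO2–MeCN, 0 → 40 °C; then TsOH·H2O (cat.), toluene, 60 °C
Reagents that add atoms: none
Why: Proposed new method: Sc(OTf)3 binds the acyl oxazolidinone as a two-point chelate, which polarizes the bond between the imide-bearing carbon and the anisyl-bearing carbon far more than the bond to the ester-bearing carbon, and positive charge develops at the benzylic carbon (future C4), stabilized by the 4-methoxyphenyl group. Phloroglucinol attacks this carbon anti to the departing carbon (SN2-like), forming C4–C4a as C4–C3' breaks, and protonation of the metal-bound imide enolate leaves C3' as CH2 in 12. The closest known reaction type is the Lewis-acid-catalysed Friedel–Crafts ring opening of 2-arylcyclopropane-1,1-diesters by electron-rich arenes, which goes with inversion at the aryl-bearing carbon; a 1,2-diacyl cyclopropane with one acceptor on each candidate bond has not been opened this way. Ring A then closes by 6-exo-trig acyl substitution of an ortho hydroxyl on the methyl ester (O1–C2, loss of methanol), preferred over the seven-membered closure on the imide. C4 is the one new stereocentre and is controlled by inversion of the cyclopropane carbon; C3 is untouched, and since aryl and ester were trans on the three-membered ring, inversion places the aryl group and the C3 side chain trans on the lactone, which is also the stable arrangement. The step needs bond selection (chelated imide against plain ester; the wrong mode would give a constitutionally different ester lactone plus free 8, so it costs material and not enantiopurity), invertive rather than ionized opening (low temperature, weakly ionizing medium, excess of a strong π-nucleophile) and mono-alkylation (three equivalent carbons, threefold excess of 11).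

Step 6
Reactants: 13 (3S,4R)-3-{2-[(4S)-4-benzyl-2-oxo-1,3-oxazolidin-3-yl]-2-oxoethyl}-5,7-dihydroxy-4-(4-methoxyphenyl)chroman-2-one
Product: 14 (3S,4R)-3-{2-[(4S)-4-benzyl-2-oxo-1,3-oxazolidin-3-yl]-2-oxoethyl}-5,7-dimethoxy-4-(4-methoxyphenyl)chroman-2-one
Conditions: MeI, K2CO3, acetone, 23 °C
Reagents that add atoms: iodomethane, CI
Why: Williamson O-methylation of the two phenols with a carbonate base in dry acetone, where no nucleophile is present to open the aryl lactone or the imide. C3 is already in its stable trans arrangement, so reversible enolization there is harmless.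

Step 7
Reactants: 15 1,2,3,4-tetramethoxybenzene
Product: 18 2,3,4,5-tetramethoxyphenol, via (2,3,4,5-tetramethoxyphenyl)lithium 16 (not isolated), via lithium trimethoxy(2,3,4,5-tetramethoxyphenyl)borate 17 (not isolated)
Conditions: n-BuLi, TMEDA, THF, 0 °C; B(OMe)3, −78 → 23 °C; then AcOH, H2O2 (30% aq.), 0 → 23 °C
Reagents that add atoms: hydrogen peroxide, OO
Why: Directed ortho-lithiation next to a methoxy group (the two free positions of 15 are symmetry-related), borylation, and oxidation of the C–B bond give the phenol in one flask.

Step 8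
Reactants: 18 2,3,4,5-tetramethoxyphenol
Product: 20 2-hydroxy-3,4,5,6-tetramethoxybenzaldehyde, via 2-(hydroxymethyl)-3,4,5,6-tetramethoxyphenol chloromagnesium salt 19 (not isolated)
Conditions: MgCl2, Et3N, (CH2O)n, MeCN, reflux; HCl aq.
Reagents that add atoms: paraformaldehyde (source of formaldehyde), C=O
Why: Magnesium-phenoxide-directed ortho-formylation: the chloromagnesium phenoxide is hydroxymethylated at the only free position, and alkoxide 19 is oxidized in the flask by hydride transfer to a second formaldehyde.

Step 9
Reactants: 20 2-hydroxy-3,4,5,6-tetramethoxybenzaldehyde, 21 4-methoxyphenylmagnesium bromide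
Product: 22 2-[hydroxy(4-methoxyphenyl)methyl]-3,4,5,6-tetramethoxyphenol (racemic)
Conditions: 21 (2.5 equiv), THF, 0 → 23 °C; NH4Cl aq.
Reagents that add atoms: none
Why: Grignard addition to the salicylaldehyde, the first equivalent being consumed by the phenol. The carbinol centre is left racemic because it becomes sp2 in quinone methide 24.

Step 10
Reactants: 14 (3S,4R)-3-{2-[(4S)-4-benzyl-2-oxo-1,3-oxazolidin-3-yl]-2-oxoethyl}-5,7-dimethoxy-4-(4-methoxyphenyl)chroman-2-one, 22 2-[hydroxy(4-methoxyphenyl)methyl]-3,4,5,6-tetramethoxyphenol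
Product: 26 (3R,4R)-5,7-dimethoxy-4-(4-methoxyphenyl)-3-[(3S,4R)-5,6,7,8-tetramethoxy-4-(4-methoxyphenyl)-2-oxochroman-3-yl]chroman-2-one, via trichlorotitanium (Z)-enolate 23 (not isolated), via ortho-quinone methide 24 (not isolated), via Michael adduct phenol 25 (not isolated)
Conditions: 14, TiCl4, i-Pr2NEt, CH2Cl2, −78 °C; then 22 premixed with TiCl4 (CH2Cl2, −78 °C), −78 → −20 °C; aqueous work-up; then PPTS (cat.), toluene, 60 °C
Reagents that add atoms: none
Why: Michael addition of the chelated (Z)-enolate 23 to quinone methide 24, then lactonization (formal oxa-[4+2] annulation); Michael additions and SN1-type alkylations by benzhydryl cations are established for titanium enolates of N-acyl oxazolidinones. The auxiliary sets C3' (attack on the enolate face opposite the benzyl group gives 3'S), and a closed transition state with titanium bridging the enolate and quinone methide oxygens sets C4': a (Z)-enolate and an aryl-outside methide give the anti adduct 25 and hence the cis lactone. Acyl transfer to the phenol releases 8 under acid catalysis, so the epimerizable cis C3' never meets base.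

Step 11
Reactants: 26 (3R,4R)-5,7-dimethoxy-4-(4-methoxyphenyl)-3-[(3S,4R)-5,6,7,8-tetramethoxy-4-(4-methoxyphenyl)-2-oxochroman-3-yl]chroman-2-one
Product: 27 (3R,4R)-5,7-dihydroxy-4-(4-hydroxyphenyl)-3-[(3S,4R)-5,6,7,8-tetrahydroxy-4-(4-hydroxyphenyl)-2-oxochroman-3-yl]chroman-2-one
Conditions: BBr3 (20 equiv), CH2Cl2, −78 → 23 °C; H2O, 0 °C (argon)
Reagents that add atoms: none
Why: BBr3 cleaves all eight aryl methyl ethers (Lewis-acid ether dealkylation via aryloxyboranes, hydrolysed on work-up). No base is present, so C3 and C3' are not enolized, and a lactone that opens transiently recloses on acidic work-up to the same constitution because both arenes carry equivalent ortho oxygens; the air-sensitive tetrahydroxy ring is handled under argon.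

## Compound list

1 | 4-methoxybenzaldehyde | COc1ccc(C=O)cc1 | starting material
2 | (E)-(4-methoxybenzylidene)hydrazine | COc1ccc(/C=N/N)cc1 | intermediate
3 | maleic anhydride | O=C1OC(=O)C=C1 | starting material
4 | 1-(diazomethyl)-4-methoxybenzene | COc1ccc(C=[N+]=[N-])cc1 | intermediate
5 | 3-(4-methoxyphenyl)-3a,6a-dihydro-3H-furo[3,4-c]pyrazole-4,6-dione (racemic, cis-fused, C3 epimers) | COc1ccc(cc1)C1N=N[C@H]2C(=O)OC(=O)[C@@H]12 | intermediate
6 | meso-6-exo-(4-methoxyphenyl)-3-oxabicyclo[3.1.0]hexane-2,4-dione (aryl trans to the anhydride ring) | COc1ccc(cc1)[C@@H]1[C@H]2C(=O)OC(=O)[C@@H]12 | intermediate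
7 | (1S,2R,3S)-2-(methoxycarbonyl)-3-(4-methoxyphenyl)cyclopropane-1-carboxylic acid | COc1ccc(cc1)[C@@H]1[C@@H](C(=O)OC)[C@H]1C(=O)O | intermediate
8 | (S)-4-benzyl-1,3-oxazolidin-2-one | O=C1N[C@@H](Cc2ccccc2)CO1 | starting material
9 | mixed pivalic anhydride of 7 | COc1ccc(cc1)[C@@H]1[C@@H](C(=O)OC)[C@H]1C(=O)OC(=O)C(C)(C)C | intermediate
10 | methyl (1R,2S,3S)-2-{[(4S)-4-benzyl-2-oxo-1,3-oxazolidin-3-yl]carbonyl}-3-(4-methoxyphenyl)cyclopropane-1-carboxylate | COc1ccc(cc1)[C@@H]1[C@@H](C(=O)OC)[C@H]1C(=O)N1[C@@H](Cc2ccccc2)COC1=O | intermediate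
11 | phloroglucinol (benzene-1,3,5-triol) | Oc1cc(O)cc(O)c1 | starting material
12 | methyl (2S)-4-[(4S)-4-benzyl-2-oxo-1,3-oxazolidin-3-yl]-2-[(R)-(4-methoxyphenyl)(2,4,6-trihydroxyphenyl)methyl]-4-oxobutanoate | Oc1cc(O)cc(O)c1[C@@H](c1ccc(OC)cc1)[C@@H](C(=O)OC)CC(=O)N1[C@@H](Cc2ccccc2)COC1=O | intermediate
13 | (3S,4R)-3-{2-[(4S)-4-benzyl-2-oxo-1,3-oxazolidin-3-yl]-2-oxoethyl}-5,7-dihydroxy-4-(4-methoxyphenyl)chroman-2-one | O=C1Oc2cc(O)cc(O)c2[C@@H](c2ccc(OC)cc2)[C@@H]1CC(=O)N1[C@@H](Cc2ccccc2)COC1=O | intermediate
14 | (3S,4R)-3-{2-[(4S)-4-benzyl-2-oxo-1,3-oxazolidin-3-yl]-2-oxoethyl}-5,7-dimethoxy-4-(4-methoxyphenyl)chroman-2-one | O=C1Oc2cc(OC)cc(OC)c2[C@@H](c2ccc(OC)cc2)[C@@H]1CC(=O)N1[C@@H](Cc2ccccc2)COC1=O | intermediate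
15 | 1,2,3,4-tetramethoxybenzene | COc1ccc(OC)c(OC)c1OC | starting material
16 | (2,3,4,5-tetramethoxyphenyl)lithium | [Li]c1cc(OC)c(OC)c(OC)c1OC | intermediate
17 | lithium trimethoxy(2,3,4,5-tetramethoxyphenyl)borate | [Li+].CO[B-](OC)(OC)c1cc(OC)c(OC)c(OC)c1OC | intermediate
18 | 2,3,4,5-tetramethoxyphenol | Oc1cc(OC)c(OC)c(OC)c1OC | intermediate
19 | 2-(hydroxymethyl)-3,4,5,6-tetramethoxyphenol (present as its chloromagnesium salt) | OCc1c(O)c(OC)c(OC)c(OC)c1OC | intermediate
20 | 2-hydroxy-3,4,5,6-tetramethoxybenzaldehyde | O=Cc1c(O)c(OC)c(OC)c(OC)c1OC | intermediate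
21 | 4-methoxyphenylmagnesium bromide | COc1ccc([Mg]Br)cc1 | starting material
22 | 2-[hydroxy(4-methoxyphenyl)methyl]-3,4,5,6-tetramethoxyphenol (racemic) | COc1ccc(cc1)C(O)c1c(O)c(OC)c(OC)c(OC)c1OC | intermediate
23 | trichlorotitanium (Z)-enolate of 14 | O=C1Oc2cc(OC)cc(OC)c2[C@@H](c2ccc(OC)cc2)[C@@H]1/C=C(\O[Ti](Cl)(Cl)Cl)N1[C@@H](Cc2ccccc2)COC1=O | intermediate
24 | (E)-6-(4-methoxybenzylidene)-2,3,4,5-tetramethoxycyclohexa-2,4-dien-1-one | COc1ccc(cc1)/C=C1/C(=O)C(OC)=C(OC)C(OC)=C1OC | intermediate
25 | open-chain Michael adduct of 23 and 24 (ring A 3R,4R; C3' S, C4' R; free C8a' phenol; acyl oxazolidinone at C2') | O=C1Oc2cc(OC)cc(OC)c2[C@@H](c2ccc(OC)cc2)[C@@H]1[C@@H](C(=O)N1[C@@H](Cc2ccccc2)COC1=O)[C@H](c1ccc(OC)cc1)c1c(O)c(OC)c(OC)c(OC)c1OC | intermediate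
26 | (3R,4R)-5,7-dimethoxy-4-(4-methoxyphenyl)-3-[(3S,4R)-5,6,7,8-tetramethoxy-4-(4-methoxyphenyl)-2-oxochroman-3-yl]chroman-2-one | O=C1Oc2cc(OC)cc(OC)c2[C@@H](c2ccc(OC)cc2)[C@@H]1[C@H]1C(=O)Oc2c(OC)c(OC)c(OC)c(OC)c2[C@H]1c1ccc(OC)cc1 | intermediate
27 | (3R,4R)-5,7-dihydroxy-4-(4-hydroxyphenyl)-3-[(3S,4R)-5,6,7,8-tetrahydroxy-4-(4-hydroxyphenyl)-2-oxochroman-3-yl]chroman-2-one | O=C1Oc2cc(O)cc(O)c2[C@@H](c2ccc(O)cc2)[C@@H]1[C@H]1C(=O)Oc2c(O)c(O)c(O)c(O)c2[C@H]1c1ccc(O)cc1 | target

## Step count and least certain steps

Total: 11 steps. Longest linear sequence: 8 steps (steps 1–6, 10, 11); the ring B branch (steps 7–9) joins at step 10.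

**Step 5 (key step).** The 4-methoxyphenyl donor may let the ring ionize to an open zwitterion before the arene attacks, which would erode the stereospecificity at C4 and with it the enantiopurity. A single acceptor on the breaking bond may also activate too weakly, the bond to the ester-bearing carbon may compete, and the chelated imide may transfer its acyl group to phloroglucinol. The fallback is known chemistry and sets out from 11:
- Acid-mediated hydroarylation–lactonization of 11 with 4-methoxycinnamic acid (CF3CO2H, 60 °C) should give racemic 5,7-dihydroxy-4-(4-methoxyphenyl)chroman-2-one F1.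
- MeI/K2CO3 gives rac-5,7-dimethoxy-4-(4-methoxyphenyl)chroman-2-one F2.
- Its enolate (LiN(SiMe3)2, THF, −78 °C) is alkylated anti to the C4 aryl group by (S)-4-benzyl-3-(bromoacetyl)-1,3-oxazolidin-2-one F3 (from 8, n-BuLi and bromoacetyl bromide). This gives 14 together with its (3R,4S) diastereomer F4, which is separated by chromatography or crystallization.
- The route is rejoined at 14.

**Step 10.** Cis/trans selectivity may be poor if the quinone methide reacts through its aryl-inside geometry or an open transition state; the 5'-methoxy group removes the usual preference for the aryl-outside form. The free hydroxyl groups of 22 may quench the enolate, the quinone methide may self-condense, and C3' may epimerize during lactonization. The fallback sets out from 22 and 14: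
- MnO2 oxidation of 22 gives (2-hydroxy-3,4,5,6-tetramethoxyphenyl)(4-methoxyphenyl)methanone F5.
- With Cs2CO3 in MeCN its phenoxide takes the acyl group from 14 (8 is released), and the aryl ester condenses with the ketone (intramolecular Knoevenagel-type condensation) to 5,6,7,8-tetramethoxy-4-(4-methoxyphenyl)-3-[(3R,4R)-5,7-dimethoxy-4-(4-methoxyphenyl)-2-oxochroman-3-yl]-2H-chromen-2-one F6.
- Hydrogenation (H2, Pd/C, elevated pressure) adds both hydrogens to one face of C3'=C4', so ring B is cis by construction, the face being chosen by ring A.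
- The route is rejoined at 26.

**Step 2.** The 1-pyrazoline may tautomerize to the 2-pyrazoline, which does not lose nitrogen; the electron-rich diazo compound may decompose to azine; unoxidized hydrazone may acylate on the anhydride; and some endo-aryl isomer may form. The fallback sets out from 1:
- TsNHNH2 gives 4-methoxybenzaldehyde N-tosylhydrazone F7.
- Pd(OAc)2-catalysed cyclopropanation of N-methylmaleimide (LiOt-Bu, 1,4-dioxane, 80 °C) gives meso-6-exo-(4-methoxyphenyl)-3-methyl-3-azabicyclo[3.1.0]hexane-2,4-dione F8.
- Hydrolysis (KOH, aqueous ethylene glycol, 120 °C, then HCl at 0 °C) gives meso cis-3-(4-methoxyphenyl)cyclopropane-1,2-dicarboxylic acid F9 (aryl trans to both carboxyl groups).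
- Ac2O closes it to 6, where the route is rejoined.

**Step 3.** Discrimination between the enantiotopic carbonyls of a cyclopropane-fused anhydride may be low or of the opposite sense, and methanolysis may be slow at −55 °C. The fallback sets out from 6:
- The N-lithio derivative of 8 (n-BuLi, THF, −78 °C) opens the anhydride to two diastereomeric imide acids: (1R,2S,3S)-2-{[(4S)-4-benzyl-2-oxo-1,3-oxazolidin-3-yl]carbonyl}-3-(4-methoxyphenyl)cyclopropane-1-carboxylic acid F10 and its (1S,2R,3R) cyclopropane isomer F11. They are separated by crystallization.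
- F10 with TMSCHN2 (toluene–MeOH) gives 10, where the route is rejoined.

## Further compounds

F1 | step 5 | rac-5,7-dihydroxy-4-(4-methoxyphenyl)chroman-2-one | O=C1CC(c2ccc(OC)cc2)c2c(O)cc(O)cc2O1
F2 | step 5 | rac-5,7-dimethoxy-4-(4-methoxyphenyl)chroman-2-one | O=C1CC(c2ccc(OC)cc2)c2c(OC)cc(OC)cc2O1
F3 | step 5 | (S)-4-benzyl-3-(bromoacetyl)-1,3-oxazolidin-2-one | O=C(CBr)N1[C@@H](Cc2ccccc2)COC1=O
F4 | step 5 | (3R,4S)-3-{2-[(4S)-4-benzyl-2-oxo-1,3-oxazolidin-3-yl]-2-oxoethyl}-5,7-dimethoxy-4-(4-methoxyphenyl)chroman-2-one | O=C1Oc2cc(OC)cc(OC)c2[C@H](c2ccc(OC)cc2)[C@H]1CC(=O)N1[C@@H](Cc2ccccc2)COC1=O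
F5 | step 10 | (2-hydroxy-3,4,5,6-tetramethoxyphenyl)(4-methoxyphenyl)methanone | COc1ccc(cc1)C(=O)c1c(O)c(OC)c(OC)c(OC)c1OC
F6 | step 10 | 5,6,7,8-tetramethoxy-4-(4-methoxyphenyl)-3-[(3R,4R)-5,7-dimethoxy-4-(4-methoxyphenyl)-2-oxochroman-3-yl]-2H-chromen-2-one | O=C1Oc2cc(OC)cc(OC)c2[C@@H](c2ccc(OC)cc2)[C@@H]1C1=C(c2ccc(OC)cc2)c2c(OC)c(OC)c(OC)c(OC)c2OC1=O
F7 | step 2 | 4-methoxybenzaldehyde N-tosylhydrazone | COc1ccc(/C=N/NS(=O)(=O)c2ccc(C)cc2)cc1
F8 | step 2 | meso-6-exo-(4-methoxyphenyl)-3-methyl-3-azabicyclo[3.1.0]hexane-2,4-dione | COc1ccc(cc1)[C@@H]1[C@H]2C(=O)N(C)C(=O)[C@@H]12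
F9 | step 2 | meso cis-3-(4-methoxyphenyl)cyclopropane-1,2-dicarboxylic acid (aryl trans to both carboxyl groups) | COc1ccc(cc1)[C@@H]1[C@@H](C(=O)O)[C@H]1C(=O)O
F10 | step 3 | (1R,2S,3S)-2-{[(4S)-4-benzyl-2-oxo-1,3-oxazolidin-3-yl]carbonyl}-3-(4-methoxyphenyl)cyclopropane-1-carboxylic acid | COc1ccc(cc1)[C@@H]1[C@@H](C(=O)O)[C@H]1C(=O)N1[C@@H](Cc2ccccc2)COC1=O
F11 | step 3 | (1S,2R,3R)-2-{[(4S)-4-benzyl-2-oxo-1,3-oxazolidin-3-yl]carbonyl}-3-(4-methoxyphenyl)cyclopropane-1-carboxylic acid | COc1ccc(cc1)[C@H]1[C@H](C(=O)O)[C@@H]1C(=O)N1[C@@H](Cc2ccccc2)COC1=O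
A1 | alternative 1 | chroman-2-ol (lactol) form of the octa-O-methyl target, C2 epimers | OC1Oc2cc(OC)cc(OC)c2[C@@H](c2ccc(OC)cc2)[C@@H]1[C@H]1C(=O)Oc2c(OC)c(OC)c(OC)c(OC)c2[C@H]1c1ccc(OC)cc1
A2 | alternative 1 | 2-[(3R,4R)-5,6,7,8-tetramethoxy-4-(4-methoxyphenyl)-2-oxochroman-3-yl]acetaldehyde (3,4-cis) | O=CC[C@H]1C(=O)Oc2c(OC)c(OC)c(OC)c(OC)c2[C@H]1c1ccc(OC)cc1
A3 | alternative 1 | 2-[hydroxy(4-methoxyphenyl)methyl]-3,5-dimethoxyphenol (racemic) | COc1ccc(cc1)C(O)c1c(O)cc(OC)cc1OC
A4 | alternative 2 | 5',8'-dihydroxy hexa-O-methyl ether of the target | O=C1Oc2cc(OC)cc(OC)c2[C@@H](c2ccc(OC)cc2)[C@@H]1[C@H]1C(=O)Oc2c(O)c(OC)c(OC)c(O)c2[C@H]1c1ccc(OC)cc1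
A5 | alternative 2 | 3-(4,5-dimethoxy-3,6-dioxocyclohexa-1,4-dien-1-yl)-3-(4-methoxyphenyl)-2-[(3R,4R)-5,7-dimethoxy-4-(4-methoxyphenyl)-2-oxochroman-3-yl]propanoic acid (C3' and C4' as in the target) | O=C1Oc2cc(OC)cc(OC)c2[C@@H](c2ccc(OC)cc2)[C@@H]1[C@@H](C(O)=O)[C@H](c1ccc(OC)cc1)C1=CC(=O)C(OC)=C(OC)C1=O
A6 | alternative 3 | octa-O-methyl ether of the target (identical with 26) | O=C1Oc2cc(OC)cc(OC)c2[C@@H](c2ccc(OC)cc2)[C@@H]1[C@H]1C(=O)Oc2c(OC)c(OC)c(OC)c(OC)c2[C@H]1c1ccc(OC)cc1
A7 | alternative 3 | (E)-2-[(3R,4R)-5,7-dimethoxy-4-(4-methoxyphenyl)-2-oxochroman-3-yl]-3-(4-methoxyphenyl)prop-2-enoic acid | O=C1Oc2cc(OC)cc(OC)c2[C@@H](c2ccc(OC)cc2)[C@@H]1/C(C(O)=O)=C\c1ccc(OC)cc1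
A8 | alternative 3 | 2,3,4,5-tetramethoxy-6-(trimethylsilyl)phenyl trifluoromethanesulfonate | COc1c(OC)c(OC)c(OC)c([Si](C)(C)C)c1OS(=O)(=O)C(F)(F)F
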